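I decided to reckon from the two peaks, not from the whole curves.

| flask | starting material | first nucleophile | second nucleophile | remark | time |
|---|---|---|---|---|---|
| autumn | 0.050 M | 1 equiv | 1.3 equiv | run made earlier |  |
| midnight | 0.050 M | 4 equiv | 1.3 equiv | run made earlier |  |
| flask | 0.050 M | 2.00 equiv | 1.30 equiv |  | 12 min |

| run | time / min | target / % |
|---|---|---|
| autumn | 0.333 | 7.2 |
| autumn | 0.667 | 10.6 |
| autumn | 1.00 | 14.0 |
| autumn | 1.50 | 15.2 |
| autumn | 2.50 | 14.6 |
| autumn | 4.00 | 10.1 |
| autumn | 8.00 | 5.1 |
| midnight | 0.333 | 17.1 |
| midnight | 0.667 | 26.0 |
| midnight | 1.00 | 29.8 |
| midnight | 1.50 | 30.8 |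
| midnight | 2.50 | 26.1 |
| midnight | 4.00 | 19.0 |
| midnight | 8.00 | 8.0 |

(scatter of a reading: 0.5 percentage points)

1. time up to 12 min at which target stands highest
2. the amount of target, in percent of the starting material charged, at that time
3. earliest time at which at least nineteen twentieths of that best amount are there, in min
4. latest time at which they still are, in min



Both runs stood highest at the reading at 1.50 min: 15.2% in the autumn run with 1 equiv of first nucleophile, and 30.8% in the midnight run with 4 equiv. So the peak rose by a factor of 2.03 while the charge rose by 4.00. That looked to me like a competition, so I took a hyperbola: peak = ceiling × charge / (charge + rival equivalents). The two readings give 2.08 equiv of rival equivalents, the charge of first nucleophile at which the hyperbola stands at half its ceiling, and a ceiling of 46.8%. The rival equivalents are a fitted constant of the two peak readings, taken at 1.3 equiv of second nucleophile. For 2.00 equiv it gave me 22.9%.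

The forecast, noting that “Quadrupling the first nucleophile only doubles the peak”, said 22.3% at 1.5 min, 0.60 percentage points below my figure, with the window from 1.03 min to 2.15 min.

The flask gave 22.7% at 1.47 min, and the window ran from 1.01 min to 2.11 min. The flask holds what that number doesn't show: at 1.47 min other capture product stood at 55.6%, more than the target. Put back into the hyperbola with the same ceiling, this result asks for 2.12 equiv of rival equivalents against the 2.08 equiv read from the runs.

    second nucleophile + target → over-reaction product (k = 0.160 /M/s)
    first nucleophile + intermediate → target (k = 27.0 /M/s)
    starting material → intermediate (k = 0.0240 /s)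
    first nucleophile ⇌ dormant form (K = 1.50, k = 0.00270 /s)
    second nucleophile + intermediate → other capture product (k = 81.0 /M/s)

For the neighbour flask with 3.40 equiv of first nucleophile, the rival equivalents gave 29.0%. The computed best there was 29.4%.

The earlier runs and the new flask were generated by integration on assumed constants, noise included.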